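## Retrosynthetic overview

1. Target 44 comes from Luche reduction of diketone 43; ring C (seven-membered) is closed last by intramolecular Pd-catalysed ketone α-arylation (C1–C16) of bromofuryl ketone 42.
2. Key fragment union (C11–C12): crossed Claisen condensation of the thioester enolate of decalin fragment 32 with 2-bromofuran-3-carbonyl chloride 36, then loss of the thioester carbon as CO2.
3. The butenolide comes from the C4 ketone (enol triflate, methoxycarbonylation, lactonisation by C19-OH); the C2 oxygen comes via an enone epoxide; 7α-OAc and 8α-Me come from the C8 ketone.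
4. The C9 quaternary centre is set by Birch reductive alkylation of enone 7; the decalin comes from Michael addition plus amino-acid-mediated aldol condensation of 2-allylcyclohexane-1,3-dione with ethyl vinyl ketone; the allyl group is cut down to C19.
5. Ring order: ring A (the dione) → ring B (annulation) → butenolide → furan attached → ring C.

Convention (assumed): clerodane numbering is used: C1–C10 decalin, C11 = CH2 and C12 = C=O of ring C, C13–C16 furan carbons (C16 bonded to C1), C17 = 8-Me, C18 = lactone C=O, C19 = lactone CH2, C20 = 9-Me; α is the face of C19 and C20, β the face of H-10.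

## Route

Step 1
Reactants: 1 cyclohexane-1,3-dione; 2 allyl bromide
Product: 3 2-allylcyclohexane-1,3-dione
Conditions: KOH, H2O, Cu powder (cat.), rt
Reagents that add atoms: none
Why: Enolate C-alkylation of a 1,3-dione in water (Stetter conditions), where the soft allyl halide favours C- over O-allylation; no stereocentre is formed.

Step 2
Reactants: 3 2-allylcyclohexane-1,3-dione; 4 ethyl vinyl ketone
Product: 5 2-allyl-2-(3-oxopentyl)cyclohexane-1,3-dione
Conditions: Et3N (cat.), EtOAc, rt
Reagents that add atoms: none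
Why: Michael addition of the stabilised dione enolate to the unhindered enone creates the quaternary carbon (future C5), still prochiral because the two ring carbonyls are enantiotopic.

Step 3
Reactants: 5 2-allyl-2-(3-oxopentyl)cyclohexane-1,3-dione
Product: 6 (8aS)-8a-allyl-5-methyl-3,4,8,8a-tetrahydronaphthalene-1,6(2H,7H)-dione
Conditions: D-phenylalanine (1.0 equiv), (1R)-(−)-10-camphorsulfonic acid (0.5 equiv), DMF, rt → 70 °C
Reagents that add atoms: none
Why: Hajos–Parrish–Eder–Sauer–Wiechert enamine aldol condensation completing the Robinson annulation; the D-amino acid differentiates the enantiotopic carbonyls and sets C5 in the sense opposite to the L-amino-acid (S-Wieland–Miescher) series, and recrystallisation raises the ee.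

Step 4
Reactants: 6 (8aS)-enedione
Product: 7 C4 mono-ethylene ketal of 6 (saturated carbonyl protected; enone intact)
Conditions: ethylene glycol, TsOH·H2O (cat.), 4 Å MS, CH2Cl2, rt
Reagents that add atoms: ethylene glycol, OCCO
Why: Acid-catalysed ketalisation is chemoselective for the saturated C4 ketone because the tetrasubstituted enone carbonyl is much less electrophilic.

Step 5
Reactants: 7 ketal enone; 8 tert-butyl bromoacetate
Product: 10 trans-decalone ester (8-oxo; 9α-Me; 9β-CH2CO2tBu; 5α-allyl; 4-ketal; H-10β), via lithium C8-enolate 9 (not isolated)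
Conditions: Li (2.2 equiv), NH3(l)/THF, tBuOH (1.0 equiv), −78 °C; NH3 evaporated; then 8, THF, −78 → 0 °C
Reagents that add atoms: none
Why: Birch-type reductive alkylation: electron transfer and axial protonation at C10 give the trans-decalin (H-10β, anti to the angular allyl) as its regiodefined lithium enolate, which is alkylated at C9 on the β-face, away from the axial angular group, so Me-20 is α and the acetate arm β.

Step 6
Reactants: 10 trans-decalone ester
Product: 11 5α-[(E)-prop-1-enyl] isomer of 10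
Conditions: RuHCl(CO)(PPh3)3 (5 mol %), PhMe, 100 °C
Reagents that add atoms: none
Why: Ruthenium-hydride alkene isomerisation (hydrometalation/β-hydride elimination) moves the terminal double bond one carbon inward, where it stops at the quaternary C5; the E/Z ratio is irrelevant for the next step.

Step 7
Reactants: 11 propenyl compound
Product: 13 19-alcohol (5α-CH2OH; 8-oxo; 4-ketal), via C19 aldehyde 12 (not isolated)
Conditions: O3, CH2Cl2/MeOH, −78 °C; Me2S; then NaBH4, −78 °C
Reagents that add atoms: ozone, [O-][O+]=O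
Why: Ozonolysis cleaves the only C=C to the neopentyl aldehyde, which NaBH4 at −78 °C reduces much faster than the hindered α-quaternary C8 ketone, leaving one carbon (C19) on C5.

Step 8
Reactants: 13 19-alcohol
Product: 14 19-O-TIPS ether
Conditions: TIPSOTf, 2,6-lutidine, CH2Cl2, 0 °C
Reagents that add atoms: triisopropylsilyl trifluoromethanesulfonate, CC(C)[Si](OS(=O)(=O)C(F)(F)F)(C(C)C)C(C)C
Why: Silylation of the primary neopentyl alcohol with the reactive silyl triflate; TIPS is chosen to survive the later acid hydrolysis of the ketal.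

Step 9
Reactants: 14 19-O-TIPS ketone
Product: 15 Δ7-enol triflate (8-OTf)
Conditions: KN(SiMe3)2, PhNTf2, THF, −78 → 0 °C
Reagents that add atoms: N-phenylbis(trifluoromethanesulfonimide), O=S(=O)(N(c1ccccc1)S(=O)(=O)C(F)(F)F)C(F)(F)F
Why: Kinetic enolate O-triflation: C9 is quaternary, so the ketone can enolise only towards C7, and the neopentyl ester CH2 is far less acidic.

Step 10
Reactants: 15 enol triflate
Product: 16 Δ7-8-methyl alkene
Conditions: Me2CuLi (CuI + 2 MeLi), THF, −15 °C
Reagents that add atoms: lithium dimethylcuprate, [Li+].C[Cu-]C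
Why: McMurry–Scott coupling of the vinyl triflate with the Gilman cuprate installs C17 as a trisubstituted alkene without touching the tert-butyl ester or ketal.

Step 11
Reactants: 16 Δ7-8-methyl alkene
Product: 18 7β-alcohol (8α-Me; 8β-H), via 7β-alkylborane 17 (not isolated)
Conditions: BH3·THF, THF, 0 °C → rt; then NaOH, H2O2, 0 °C
Reagents that add atoms: hydrogen peroxide, OO
Why: Brown hydroboration–oxidation: syn anti-Markovnikov addition from the β-face (the α-face is screened by the axial C19 and C20 groups) puts boron on C7 and hydrogen on C8, giving 7β-OH and the equatorial 8α-methyl.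

Step 12
Reactants: 18 7β-alcohol
Product: 19 7-ketone (8α-Me)
Conditions: DMP, NaHCO3, CH2Cl2, rt
Reagents that add atoms: none
Why: Dess–Martin oxidation under buffered neutral conditions; the epimerisable C8 centre already carries the equatorial 8α-methyl, which is also the thermodynamic epimer, so its configuration is secure.

Step 13
Reactants: 19 7-ketone
Product: 20 7α-alcohol (axial)
Conditions: LiBH(sBu)3, THF, −78 °C
Reagents that add atoms: none
Why: Bulky-hydride (L-Selectride) reduction: axial attack from the α-face is blocked by the syn-axial C19 and C20 groups, so hydride enters from the β-face and gives the axial 7α-alcohol.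

Step 14
Reactants: 20 7α-alcohol
Product: 21 7α-acetate
Conditions: Ac2O, DMAP (2 equiv), Et3N, PhMe, 80 °C
Reagents that add atoms: acetic anhydride, CC(=O)OC(C)=O
Why: DMAP-catalysed acylation (Steglich-type N-acylpyridinium transfer) under forcing conditions because the 7α-OH is 1,3-diaxial to C19 and C20; no other hydroxyl is present.

Step 15
Reactants: 21 7α-acetate ketal
Product: 22 4-ketone
Conditions: 1 M HCl, THF, rt
Reagents that add atoms: water, O
Why: Acid-catalysed ketal hydrolysis; the tert-butyl ester, TIPS ether and hindered acetate survive dilute aqueous acid at room temperature.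

Step 16
Reactants: 22 4-ketone
Product: 24 Δ2-en-4-one, via Δ3 trimethylsilyl enol ether 23 (not isolated)
Conditions: LiN(SiMe3)2, TMSCl, THF, −78 °C; then Pd(OAc)2 (1.1 equiv), MeCN, rt
Reagents that add atoms: none
Why: Saegusa–Ito oxidation: the C4 ketone can enolise only towards C3 (C5 is quaternary), and palladium diacetate converts the silyl enol ether into the Δ2 enone by β-hydride elimination.

Step 17
Reactants: 24 Δ2-en-4-one
Product: 25 2β,3β-epoxy-4-ketone
Conditions: tBuOOH, DBU, CH2Cl2, 0 °C → rt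
Reagents that add atoms: tert-butyl hydroperoxide, CC(C)(C)OO
Why: Weitz–Scheffer nucleophilic epoxidation; hydroperoxide adds axially to C2 on the β-face, anti to the axial C19 substituent, giving the 2β,3β-epoxide (either C2 epimer would serve because C2 becomes a ketone in step 29).

Step 18
Reactants: 25 epoxy ketone
Product: 26 2β-hydroxy-4-ketone
Conditions: SmI2 (2.2 equiv), THF/MeOH, −90 °C
Reagents that add atoms: none
Why: Single-electron reduction of the α,β-epoxy ketone by SmI2 cleaves the Cα–O bond selectively to give the β-hydroxy ketone with C2 untouched.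

Step 19
Reactants: 26 2β-hydroxy-4-ketone
Product: 27 2β-OTBS-4-ketone
Conditions: TBSCl, imidazole, DMF, rt
Reagents that add atoms: tert-butyldimethylsilyl chloride, CC(C)(C)[Si](C)(C)Cl
Why: Standard silylation of the only free hydroxyl, masking the aldol-type alcohol against retro-aldol and dehydration.

Step 20
Reactants: 27 2β-OTBS-4-ketone
Product: 28 Δ3-enol triflate (4-OTf)
Conditions: KN(SiMe3)2, PhNTf2, THF, −78 °C
Reagents that add atoms: N-phenylbis(trifluoromethanesulfonimide), O=S(=O)(N(c1ccccc1)S(=O)(=O)C(F)(F)F)C(F)(F)F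
Why: Kinetic enolate O-triflation at −78 °C; enolisation is again possible only towards C3, and at this temperature triflation outruns E1cB loss of the β-silyloxy group.

Step 21
Reactants: 28 Δ3-enol triflate
Product: 29 Δ3-C18 methyl ester
Conditions: Pd(OAc)2 (5 mol %), PPh3, CO (1 atm), MeOH, Et3N, DMF, 60 °C
Reagents that add atoms: carbon monoxide, [C-]#[O+]; methanol, CO
Why: Palladium-catalysed alkoxycarbonylation of the vinyl triflate (oxidative addition, CO insertion, methanolysis) introduces C18 as the α,β-unsaturated ester.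

Step 22
Reactants: 29 tert-butyl ester
Product: 31 side-chain carboxylic acid (9β-CH2CO2H), via trimethylsilyl ester 30 (not isolated)
Conditions: TMSOTf, 2,6-lutidine, CH2Cl2, 0 °C → rt; aqueous work-up
Reagents that add atoms: none
Why: Silyl-triflate cleavage of the tert-butyl ester by loss of isobutene gives the silyl ester, hydrolysed on work-up; TBS and TIPS ethers, the methyl ester and the acetate are inert to TMSOTf/2,6-lutidine.

Step 23
Reactants: 31 carboxylic acid
Product: 32 S-phenyl thioester (9β-CH2COSPh)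
Conditions: PhSH, DCC, DMAP (cat.), CH2Cl2, 0 °C → rt
Reagents that add atoms: thiophenol, Sc1ccccc1
Why: Steglich thioesterification via the O-acylisourea; no free alcohol competes.

Step 24
Reactants: 33 furan-3-carboxylic acid
Product: 35 2-bromofuran-3-carboxylic acid, via dilithio furoate 34 (not isolated)
Conditions: LiN(CHMe2)2 (2.2 equiv), THF, −78 °C; then BrCl2C–CCl2Br, −78 °C → rt; HCl work-up
Reagents that add atoms: 1,2-dibromo-1,1,2,2-tetrachloroethane, BrC(Cl)(Cl)C(Cl)(Cl)Br
Why: Directed ortho-lithiation of the carboxylate dianion occurs only at C2 of the furan (between O and CO2Li), and the aryllithium is brominated by the electrophilic bromine source.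

Step 25
Reactants: 35 2-bromofuran-3-carboxylic acid
Product: 36 2-bromofuran-3-carbonyl chloride
Conditions: (COCl)2, DMF (cat.), CH2Cl2, rt
Reagents that add atoms: oxalyl chloride, O=C(Cl)C(Cl)=O
Why: Vilsmeier-type (DMF-catalysed) conversion of the acid to the acid chloride.

Step 26 (key fragment union)
Reactants: 32 S-phenyl thioester; 36 2-bromofuran-3-carbonyl chloride
Product: 37 β-keto thioester (C11 carries COSPh and the 2-bromofuran-3-yl ketone C12; C11 epimers)
Conditions: MgBr2·OEt2 (2.5 equiv), EtN(CHMe2)2 (3 equiv), CH2Cl2, rt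
Reagents that add atoms: none
Why: Crossed Claisen condensation under soft enolisation: only the thioester is acidic enough to give the magnesium enolate (acetate, methyl enoate and silyl ethers are untouched), it is C-acylated by the acid chloride to forge C11–C12, and chelation of the β-keto thioester product prevents a second acylation.

Step 27
Reactants: 37 β-keto thioester
Product: 39 2-bromofuran-3-yl ketone (C11H2–C12=O; 2β-OTBS; 19-OTIPS; 18-CO2Me; 7α-OAc), via β-keto acid 38 (not isolated)
Conditions: AgOCOCF3, THF/H2O, 50 °C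
Reagents that add atoms: none
Why: Thiophilic silver activates the thioester for hydrolysis and the resulting β-keto acid decarboxylates on warming, leaving the furyl ketone with C11 as CH2.

Step 28
Reactants: 39 bis-silyl ether methyl ester
Product: 41 2β-hydroxy-Δ3-18,19-olide, via 2β,19-diol methyl ester 40 (not isolated)
Conditions: HF·pyridine, THF, rt; then PPTS (cat.), PhMe, 60 °C
Reagents that add atoms: none
Why: Fluoride-mediated desilylation frees the C2 and C19 hydroxyls, and the C19 alcohol undergoes acid-catalysed 5-exo transesterification with the adjacent C18 methyl ester to form the butenolide; the C2 hydroxyl is trans to C18 across C3=C4 and cannot lactonise.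

Step 29
Reactants: 41 2β-hydroxy butenolide
Product: 42 2-oxo-Δ3-18,19-olide
Conditions: DMP, NaHCO3, CH2Cl2, rt
Reagents that add atoms: none
Why: Dess–Martin oxidation of the only free (allylic) alcohol gives the ene-dione and removes the temporary C2 stereocentre.

Step 30
Reactants: 42 2-oxo bromofuryl ketone
Product: 43 tetracyclic 2,12-diketone (ring C closed; H-1α; C16 β)
Conditions: Pd2(dba)3 (5 mol %), Xantphos, Cs2CO3, PhMe (0.005 M), 90 °C
Reagents that add atoms: none
Why: Buchwald–Hartwig-type intramolecular ketone α-arylation: oxidative addition of zerovalent palladium into the furyl bromide, capture of the cross-conjugated C1 enolate (the only enolate that can cyclise; there is no γ-hydrogen) and reductive elimination close the seven-membered ring, and the epimerisable C1 settles in the trans-fused arrangement imposed by the β-oriented C11 tether.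

Step 31
Reactants: 43 tetracyclic diketone
Product: 44 target (CNP0182929.1)
Conditions: NaBH4, CeCl3·7H2O, MeOH, −78 °C
Reagents that add atoms: none
Why: Luche reduction: cerium-assisted 1,2-hydride delivery to the most electrophilic carbonyl (the ene-dione ketone, not the furyl ketone, lactone or acetate) along the axial β-trajectory gives the equatorial 2α-alcohol trans to the C1–C16 bond.

## Compound list

1 | cyclohexane-1,3-dione | O=C1CCCC(=O)C1 | starting material
2 | allyl bromide | C=CCBr | starting material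
3 | 2-allylcyclohexane-1,3-dione | C=CCC1C(=O)CCCC1=O | intermediate
4 | ethyl vinyl ketone (pent-1-en-3-one) | CCC(=O)C=C | starting material
5 | 2-allyl-2-(3-oxopentyl)cyclohexane-1,3-dione | CCC(=O)CCC1(CC=C)C(=O)CCCC1=O | intermediate
6 | (8aS)-8a-allyl-5-methyl-3,4,8,8a-tetrahydronaphthalene-1,6(2H,7H)-dione | C1C[C@@]2(CC=C)C(=O)CCCC2=C(C)C1=O | intermediate
7 | C4 mono-ethylene ketal of 6 | C1C[C@@]2(CC=C)C3(OCCO3)CCCC2=C(C)C1=O | intermediate
8 | tert-butyl bromoacetate | CC(C)(C)OC(=O)CBr | starting material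
9 | lithium C8-enolate (trans-fused; H-10β) | C1C[C@@]2(CC=C)C3(OCCO3)CCC[C@@H]2C(C)=C1O[Li] | intermediate
10 | trans-decalone ester (8-oxo; 9α-Me; 9β-CH2CO2tBu; 5α-allyl; 4-ketal; H-10β) | C1C[C@@]2(CC=C)C3(OCCO3)CCC[C@@H]2[C@@](C)(CC(=O)OC(C)(C)C)C1=O | intermediate
11 | 5α-[(E)-prop-1-enyl] isomer of 10 | C1C[C@@]2(/C=C/C)C3(OCCO3)CCC[C@@H]2[C@@](C)(CC(=O)OC(C)(C)C)C1=O | intermediate
12 | C19 aldehyde (5α-CHO) | C1C[C@@]2(C=O)C3(OCCO3)CCC[C@@H]2[C@@](C)(CC(=O)OC(C)(C)C)C1=O | intermediate
13 | 19-alcohol (5α-CH2OH) | C1C[C@@]2(CO)C3(OCCO3)CCC[C@@H]2[C@@](C)(CC(=O)OC(C)(C)C)C1=O | intermediate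
14 | 19-O-TIPS ether | C1C[C@@]2(CO[Si](C(C)C)(C(C)C)C(C)C)C3(OCCO3)CCC[C@@H]2[C@@](C)(CC(=O)OC(C)(C)C)C1=O | intermediate
15 | Δ7-enol triflate (8-OTf) | C1[C@@]2(CO[Si](C(C)C)(C(C)C)C(C)C)C3(OCCO3)CCC[C@@H]2[C@@](C)(CC(=O)OC(C)(C)C)C(OS(=O)(=O)C(F)(F)F)=C1 | intermediate
16 | Δ7-8-methyl alkene | C1[C@@]2(CO[Si](C(C)C)(C(C)C)C(C)C)C3(OCCO3)CCC[C@@H]2[C@@](C)(CC(=O)OC(C)(C)C)C(C)=C1 | intermediate
17 | 7β-alkylborane (8α-Me) | B[C@H]1C[C@@]2(CO[Si](C(C)C)(C(C)C)C(C)C)C3(OCCO3)CCC[C@@H]2[C@@](C)(CC(=O)OC(C)(C)C)[C@@H]1C | intermediate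
18 | 7β-alcohol (8α-Me) | O[C@H]1C[C@@]2(CO[Si](C(C)C)(C(C)C)C(C)C)C3(OCCO3)CCC[C@@H]2[C@@](C)(CC(=O)OC(C)(C)C)[C@@H]1C | intermediate
19 | 7-ketone (8α-Me) | O=C1C[C@@]2(CO[Si](C(C)C)(C(C)C)C(C)C)C3(OCCO3)CCC[C@@H]2[C@@](C)(CC(=O)OC(C)(C)C)[C@@H]1C | intermediate
20 | 7α-alcohol (axial) | O[C@@H]1C[C@@]2(CO[Si](C(C)C)(C(C)C)C(C)C)C3(OCCO3)CCC[C@@H]2[C@@](C)(CC(=O)OC(C)(C)C)[C@@H]1C | intermediate
21 | 7α-acetate | CC(=O)O[C@@H]1C[C@@]2(CO[Si](C(C)C)(C(C)C)C(C)C)C3(OCCO3)CCC[C@@H]2[C@@](C)(CC(=O)OC(C)(C)C)[C@@H]1C | intermediate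
22 | 4-ketone | CC(=O)O[C@@H]1C[C@@]2(CO[Si](C(C)C)(C(C)C)C(C)C)C(=O)CCC[C@@H]2[C@@](C)(CC(=O)OC(C)(C)C)[C@@H]1C | intermediate
23 | Δ3 trimethylsilyl enol ether | CC(=O)O[C@@H]1C[C@@]2(CO[Si](C(C)C)(C(C)C)C(C)C)C(O[Si](C)(C)C)=CCC[C@@H]2[C@@](C)(CC(=O)OC(C)(C)C)[C@@H]1C | intermediate
24 | Δ2-en-4-one | CC(=O)O[C@@H]1C[C@@]2(CO[Si](C(C)C)(C(C)C)C(C)C)C(=O)C=CC[C@@H]2[C@@](C)(CC(=O)OC(C)(C)C)[C@@H]1C | intermediate
25 | 2β,3β-epoxy-4-ketone | CC(=O)O[C@@H]1C[C@@]2(CO[Si](C(C)C)(C(C)C)C(C)C)C(=O)[C@H]3O[C@H]3C[C@@H]2[C@@](C)(CC(=O)OC(C)(C)C)[C@@H]1C | intermediate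
26 | 2β-hydroxy-4-ketone | CC(=O)O[C@@H]1C[C@@]2(CO[Si](C(C)C)(C(C)C)C(C)C)C(=O)C[C@@H](O)C[C@@H]2[C@@](C)(CC(=O)OC(C)(C)C)[C@@H]1C | intermediate
27 | 2β-OTBS-4-ketone | CC(=O)O[C@@H]1C[C@@]2(CO[Si](C(C)C)(C(C)C)C(C)C)C(=O)C[C@@H](O[Si](C)(C)C(C)(C)C)C[C@@H]2[C@@](C)(CC(=O)OC(C)(C)C)[C@@H]1C | intermediate
28 | Δ3-enol triflate (4-OTf) | CC(=O)O[C@@H]1C[C@@]2(CO[Si](C(C)C)(C(C)C)C(C)C)C(OS(=O)(=O)C(F)(F)F)=C[C@@H](O[Si](C)(C)C(C)(C)C)C[C@@H]2[C@@](C)(CC(=O)OC(C)(C)C)[C@@H]1C | intermediate
29 | Δ3-C18 methyl ester | CC(=O)O[C@@H]1C[C@@]2(CO[Si](C(C)C)(C(C)C)C(C)C)C(C(=O)OC)=C[C@@H](O[Si](C)(C)C(C)(C)C)C[C@@H]2[C@@](C)(CC(=O)OC(C)(C)C)[C@@H]1C | intermediate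
30 | trimethylsilyl ester of the side-chain acid | CC(=O)O[C@@H]1C[C@@]2(CO[Si](C(C)C)(C(C)C)C(C)C)C(C(=O)OC)=C[C@@H](O[Si](C)(C)C(C)(C)C)C[C@@H]2[C@@](C)(CC(=O)O[Si](C)(C)C)[C@@H]1C | intermediate
31 | side-chain carboxylic acid (9β-CH2CO2H) | CC(=O)O[C@@H]1C[C@@]2(CO[Si](C(C)C)(C(C)C)C(C)C)C(C(=O)OC)=C[C@@H](O[Si](C)(C)C(C)(C)C)C[C@@H]2[C@@](C)(CC(=O)O)[C@@H]1C | intermediate
32 | S-phenyl thioester (9β-CH2COSPh) | CC(=O)O[C@@H]1C[C@@]2(CO[Si](C(C)C)(C(C)C)C(C)C)C(C(=O)OC)=C[C@@H](O[Si](C)(C)C(C)(C)C)C[C@@H]2[C@@](C)(CC(=O)Sc3ccccc3)[C@@H]1C | intermediate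
33 | furan-3-carboxylic acid | OC(=O)c1ccoc1 | starting material
34 | dilithio furoate (lithium 2-lithiofuran-3-carboxylate) | [Li]OC(=O)c1ccoc1[Li] | intermediate
35 | 2-bromofuran-3-carboxylic acid | OC(=O)c1ccoc1Br | intermediate
36 | 2-bromofuran-3-carbonyl chloride | ClC(=O)c1ccoc1Br | intermediate
37 | β-keto thioester (C11 epimers) | CC(=O)O[C@@H]1C[C@@]2(CO[Si](C(C)C)(C(C)C)C(C)C)C(C(=O)OC)=C[C@@H](O[Si](C)(C)C(C)(C)C)C[C@@H]2[C@@](C)(C(C(=O)Sc3ccccc3)C(=O)c3ccoc3Br)[C@@H]1C | intermediate
38 | β-keto acid | CC(=O)O[C@@H]1C[C@@]2(CO[Si](C(C)C)(C(C)C)C(C)C)C(C(=O)OC)=C[C@@H](O[Si](C)(C)C(C)(C)C)C[C@@H]2[C@@](C)(C(C(=O)O)C(=O)c3ccoc3Br)[C@@H]1C | intermediate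
39 | 2-bromofuran-3-yl ketone (2β-OTBS; 19-OTIPS; 18-CO2Me; 7α-OAc) | CC(=O)O[C@@H]1C[C@@]2(CO[Si](C(C)C)(C(C)C)C(C)C)C(C(=O)OC)=C[C@@H](O[Si](C)(C)C(C)(C)C)C[C@@H]2[C@@](C)(CC(=O)c3ccoc3Br)[C@@H]1C | intermediate
40 | 2β,19-diol methyl ester | CC(=O)O[C@@H]1C[C@@]2(CO)C(C(=O)OC)=C[C@@H](O)C[C@@H]2[C@@](C)(CC(=O)c3ccoc3Br)[C@@H]1C | intermediate
41 | 2β-hydroxy-Δ3-18,19-olide | CC(=O)O[C@@H]1C[C@@]23COC(=O)C2=C[C@@H](O)C[C@@H]3[C@@](C)(CC(=O)c4ccoc4Br)[C@@H]1C | intermediate
42 | 2-oxo-Δ3-18,19-olide | CC(=O)O[C@@H]1C[C@@]23COC(=O)C2=CC(=O)C[C@@H]3[C@@](C)(CC(=O)c4ccoc4Br)[C@@H]1C | intermediate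
43 | tetracyclic 2,12-diketone (H-1α) | CC(=O)O[C@@H]1C[C@@]23COC(=O)C2=CC(=O)[C@H]2c4occc4C(=O)C[C@@](C)([C@@H]1C)[C@@H]23 | intermediate
44 | CNP0182929.1 | CC(=O)O[C@@H]1C[C@@]23COC(=O)C2=C[C@H](O)[C@H]2c4occc4C(=O)C[C@@](C)([C@@H]1C)[C@@H]23 | target

## Step count and risks

Total: 31 steps. Longest linear sequence: 29 steps (steps 1–23 and 26–31, from cyclohexane-1,3-dione); the furan branch is 2 steps (24–25).

Most likely to fail:

- Step 30 (palladium α-arylation closing ring C). The ene-dione 42 is base-sensitive and protodebromination or aldol-type side reactions may win. The fallback closes the ring without an enolate and sets out from 41. Dehydration of the allylic alcohol (Burgess reagent, PhMe, 60 °C) gives the ring A 1,3-diene lactone F1. Intramolecular Heck-type carbopalladation of C1=C2 by the furyl bromide (Pd(OAc)2, P(o-tol)3, NaOAc, DMF, 80 °C) delivers C16 to C1 from the β-face, the only face the C11 tether reaches. The resulting π-allylpalladium (C2–C4) is opened by external acetate at C2 on the α-face, restoring the conjugated C3=C4 and giving the 2α,7α-diacetate F2. Selective methanolysis of the unhindered allylic 2-acetate (K2CO3, MeOH, 0 °C; the 7α-acetate is shielded by C19 and C20) comes back to the route at 44.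

- Step 26 (crossed Claisen on a neopentyl thioester). C-acylation next to the quaternary C9 may stall or give O-acylation. The fallback makes the same bond by aldol addition and oxidation and sets out from 32. Acid chloride 36 is reduced (LiAlH(OtBu)3, THF, −78 °C) to 2-bromofuran-3-carbaldehyde F3. The magnesium enolate of 32 (MgBr2·OEt2, EtN(CHMe2)2, CH2Cl2) adds to this smaller and more electrophilic aldehyde to give the β-hydroxy thioester F4. Dess–Martin oxidation comes back to the route at 37.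

- Step 14 (acetylation of the 7α-hydroxyl). The alcohol is 1,3-diaxial to both C19 and C20 and may resist acylation. The fallback puts the acetate on oxygen while C7 is still sp2 and sets out from 19. Enolisation (possible only towards C8) and O-acylation (KN(SiMe3)2, THF, −78 °C; then Ac2O) give the Δ7 enol acetate F5. Hydrogenation from the open β-face (H2 50 bar, [Ir(cod)(PCy3)(py)]PF6, CH2Cl2) adds both hydrogens syn, setting 7α-OAc and 8α-Me together, and comes back to the route at 21.

## Further compounds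

F1 | step 30 | ring A 1,3-diene lactone (Δ1,Δ3-18,19-olide; bromofuryl ketone) | CC(=O)O[C@@H]1C[C@@]23COC(=O)C2=CC=C[C@@H]3[C@@](C)(CC(=O)c4ccoc4Br)[C@@H]1C
F2 | step 30 | 2α,7α-diacetate (2-O-acetyl target) | CC(=O)O[C@@H]1C[C@@]23COC(=O)C2=C[C@H](OC(C)=O)[C@H]2c4occc4C(=O)C[C@@](C)([C@@H]1C)[C@@H]23
F3 | step 26 | 2-bromofuran-3-carbaldehyde | O=Cc1ccoc1Br
F4 | step 26 | β-hydroxy thioester (C11 and C12 epimers) | CC(=O)O[C@@H]1C[C@@]2(CO[Si](C(C)C)(C(C)C)C(C)C)C(C(=O)OC)=C[C@@H](O[Si](C)(C)C(C)(C)C)C[C@@H]2[C@@](C)(C(C(=O)Sc3ccccc3)C(O)c3ccoc3Br)[C@@H]1C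
F5 | step 14 | Δ7 enol acetate (7-OAc; 8-Me) | C1[C@@]2(CO[Si](C(C)C)(C(C)C)C(C)C)C3(OCCO3)CCC[C@@H]2[C@@](C)(CC(=O)OC(C)(C)C)C(C)=C1OC(C)=O
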